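**Retrosynthetic overview**
1. Target ⇐ global desilylation of a bis-silyl ester ⇐ Steglich esterification of the ring C8 alcohol with 4-(silyloxy)benzoic acid.
2. The only ring formed (the ten-membered carbocycle) is closed last among the C–C bonds, at C8–C9, by a proposed intramolecular allylboration of a C1 α-chiral allyl pinacolboronate onto a C8 aldehyde; this also sets C8 and the Z C1=C10 alkene.
3. Allylboronate ⇐ primary N,N-diisopropylcarbamate by sparteine-mediated lithiation–borylation with isopropenyl pinacolboronate.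
4. C6 and C7 ⇐ Evans syn aldol of (R)-4-benzyl-3-isovaleryl-oxazolidinone with a Z-enal.
5. Z-enal (C1–C6, carrying the Z C4=C5 alkene) ⇐ neryl acetate by epoxidation and periodate cleavage.

Assumption: the SMILES is read literally, so both ring alkenes are Z and the stereotriad is all-syn, 6S,7R,8R in germacrane numbering (1R,2R,3S in the cyclodecadienyl name).
Atom labels in the text use germacrane numbering: C1=C10(Me)–C9–C8(OAr)–C7(iPr)–C6(OH)–C5=C4(Me)–C3–C2.

**Route**

Step 1
Reactants: 1 neryl acetate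
Product: 2 (2Z)-5-(3,3-dimethyloxiran-2-yl)-3-methylpent-2-en-1-yl acetate (racemic)
Conditions: mCPBA (1.05 equiv), CH2Cl2, −10 → 0 °C
Reagents that add atoms: mCPBA (3-chloroperoxybenzoic acid), OOC(=O)c1cccc(Cl)c1
Why: Prilezhaev epoxidation is much faster at the remote, electron-rich 6,7-alkene than at the 2,3-alkene deactivated by the allylic acetate, and the new stereocentre is irrelevant because it is excised in step 2.

Step 2
Reactants: 2 (2Z)-5-(3,3-dimethyloxiran-2-yl)-3-methylpent-2-en-1-yl acetate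
Product: 4 (2Z)-3-methyl-6-oxohex-2-en-1-yl acetate, via diol 3 (not isolated)
Conditions: H5IO6 (1.1 equiv), THF/H2O (5:1), 0 °C, 1 h
Reagents that add atoms: none
Why: Aqueous periodic acid opens the epoxide to the vicinal diol and cleaves it in the same flask (Malaprade glycol cleavage), releasing acetone and leaving the Z-alkene and the acetate untouched.

Step 3
Reactants: 4 (2Z)-3-methyl-6-oxohex-2-en-1-yl acetate
Product: 5 (2Z)-6-hydroxy-3-methylhex-2-en-1-yl acetate
Conditions: NaBH4 (0.5 equiv), MeOH, 0 °C, 15 min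
Reagents that add atoms: none
Why: Chemoselective borohydride reduction of the aldehyde, which is far faster than attack on the acetate at 0 °C.

Step 4
Reactants: 5 (2Z)-6-hydroxy-3-methylhex-2-en-1-yl acetate
Product: 6 (2Z)-6-{[di(propan-2-yl)carbamoyl]oxy}-3-methylhex-2-en-1-yl acetate
Conditions: i-Pr2NCOCl (1.3 equiv), Et3N (1.5 equiv), CH2Cl2, reflux, 24 h
Reagents that add atoms: N,N-diisopropylcarbamoyl chloride, CC(C)N(C(C)C)C(Cl)=O
Why: O-Carbamoylation of the primary alcohol installs the Hoppe carbamate that later directs asymmetric α-lithiation at C1 and that is inert to the oxidants, Lewis acids and hydrides used in between.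

Step 5
Reactants: 6 (2Z)-6-{[di(propan-2-yl)carbamoyl]oxy}-3-methylhex-2-en-1-yl acetate
Product: 7 (4Z)-6-hydroxy-4-methylhex-4-en-1-yl N,N-di(propan-2-yl)carbamate
Conditions: K2CO3 (0.2 equiv), MeOH, 0 °C → rt
Reagents that add atoms: none
Why: Base-catalysed transesterification removes the acetate as methyl acetate while the hindered diisopropylcarbamate does not react with methoxide.

Step 6
Reactants: 7 (4Z)-6-hydroxy-4-methylhex-4-en-1-yl N,N-di(propan-2-yl)carbamate
Product: 8 (4Z)-4-methyl-6-oxohex-4-en-1-yl N,N-di(propan-2-yl)carbamate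
Conditions: PhI(OAc)2 (1.1 equiv), TEMPO (2,2,6,6-tetramethylpiperidin-1-oxyl, 10 mol%), CH2Cl2, 0 °C → rt
Reagents that add atoms: none
Why: The nitroxyl-catalysed oxidation of the allylic alcohol stops at the enal and, as for nerol to neral, proceeds without Z to E isomerisation because no strong acid or base is present.

Step 7
Reactants: 9 (4R)-4-benzyl-1,3-oxazolidin-2-one; 10 3-methylbutanoyl chloride
Product: 12 (4R)-4-benzyl-3-(3-methylbutanoyl)-1,3-oxazolidin-2-one, via lithium oxazolidinide 11 (not isolated)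
Conditions: n-BuLi (1.0 equiv), THF, −78 °C; then 10, −78 → 0 °C
Reagents that add atoms: none
Why: N-Acylation of the lithiated oxazolidinone by the acid chloride is the standard loading of an Evans auxiliary and does not touch its stereocentre.

Step 8
Reactants: 12 (4R)-4-benzyl-3-(3-methylbutanoyl)-1,3-oxazolidin-2-one; 8 (4Z)-4-methyl-6-oxohex-4-en-1-yl N,N-di(propan-2-yl)carbamate
Product: 15 (4R)-4-benzyl-3-[(2R,3S,4Z)-8-{[di(propan-2-yl)carbamoyl]oxy}-3-hydroxy-5-methyl-2-(propan-2-yl)oct-4-enoyl]-1,3-oxazolidin-2-one, via dibutylboron Z-enolate 13 (not isolated), via boron aldolate 14 (not isolated)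
Conditions: n-Bu2BOTf (1.2 equiv), i-Pr2NEt (1.4 equiv), CH2Cl2, 0 °C; then 8, −78 → 0 °C; then pH 7 buffer, MeOH, 30% H2O2, 0 °C
Reagents that add atoms: none
Why: Evans syn aldol reaction, in which the Z-boron enolate adds through a closed Zimmerman–Traxler chair on the face opposite the benzyl group of the R auxiliary, setting C7 (R) and C6 (S) syn with dr typically above 20:1, while the low temperature keeps the Z-enal from isomerising.

Step 9
Reactants: 15 the aldol adduct
Product: 16 (4R)-4-benzyl-3-[(2R,3S,4Z)-3-[(tert-butyldimethylsilyl)oxy]-8-{[di(propan-2-yl)carbamoyl]oxy}-5-methyl-2-(propan-2-yl)oct-4-enoyl]-1,3-oxazolidin-2-one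
Conditions: TBSOTf (1.5 equiv), 2,6-lutidine (2.5 equiv), CH2Cl2, −78 → 0 °C
Reagents that add atoms: tert-butyldimethylsilyl triflate (TBSOTf), CC(C)(C)[Si](C)(C)OS(=O)(=O)C(F)(F)F
Why: Silyl triflate with a hindered pyridine base silylates the hindered secondary allylic hydroxyl without retro-aldol cleavage or epimerisation at C7, and keeps O6 distinguished from O8 to the end.

Step 10
Reactants: 16 the silylated imide
Product: 17 (4Z,6S,7S)-6-[(tert-butyldimethylsilyl)oxy]-8-hydroxy-4-methyl-7-(propan-2-yl)oct-4-en-1-yl N,N-di(propan-2-yl)carbamate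
Conditions: LiBH4 (2 equiv), MeOH (2 equiv), THF, 0 °C → rt
Reagents that add atoms: none
Why: Reductive cleavage of the N-acyl oxazolidinone by borohydride occurs at the exocyclic carbonyl and frees the auxiliary, while the carbamate and the silyl ether are inert and no stereocentre is touched (the C7 descriptor changes only through priorities).

Step 11
Reactants: 17 the primary alcohol
Product: 18 (4Z,6S,7S)-6-[(tert-butyldimethylsilyl)oxy]-4-methyl-7-(propan-2-yl)-8-[(triethylsilyl)oxy]oct-4-en-1-yl N,N-di(propan-2-yl)carbamate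
Conditions: Et3SiCl (1.2 equiv), imidazole (2 equiv), CH2Cl2, 0 °C
Reagents that add atoms: chlorotriethylsilane, CC[Si](Cl)(CC)CC
Why: Silylation masks O8 against s-BuLi as a primary triethylsilyl ether that can later be removed in the presence of the secondary tert-butyldimethylsilyl ether.

Step 12
Reactants: 18 the carbamate; 19 4,4,5,5-tetramethyl-2-(prop-1-en-2-yl)-1,3,2-dioxaborolane
Product: 22 2-[(3R,6Z,8S,9S)-8-[(tert-butyldimethylsilyl)oxy]-2,6-dimethyl-9-(propan-2-yl)-10-[(triethylsilyl)oxy]deca-1,6-dien-3-yl]-4,4,5,5-tetramethyl-1,3,2-dioxaborolane, via S-lithiated carbamate 20 (not isolated), via lithium boronate complex 21 (not isolated)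
Conditions: s-BuLi (1.3 equiv), (−)-sparteine (1.3 equiv), Et2O, −78 °C, 5 h; then 19 (1.5 equiv), −78 °C, 1 h; then 35 °C, 12 h
Reagents that add atoms: none
Why: Hoppe–Aggarwal lithiation–borylation, in which (−)-sparteine directs removal of the pro-S hydrogen at C1, the boronic ester is captured with retention, and 1,2-migration of the propen-2-yl group with inversion expels the carbamate, so the boron-bearing C1 is set as R under reagent control.

Step 13
Reactants: 22 the allylboronate
Product: 23 (2S,3S,4Z,8R)-3-[(tert-butyldimethylsilyl)oxy]-5,9-dimethyl-2-(propan-2-yl)-8-(4,4,5,5-tetramethyl-1,3,2-dioxaborolan-2-yl)deca-4,9-dien-1-ol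
Conditions: PPTS (pyridinium p-toluenesulfonate, 10 mol%), MeOH/CH2Cl2 (1:1), 0 °C
Reagents that add atoms: none
Why: Mild acid-catalysed methanolysis cleaves the primary triethylsilyl ether far faster than the hindered secondary tert-butyldimethylsilyl ether and leaves the pinacolboronate intact.

Step 14
Reactants: 23 the hydroxy allylboronate
Product: 24 (2R,3S,4Z,8R)-3-[(tert-butyldimethylsilyl)oxy]-5,9-dimethyl-2-(propan-2-yl)-8-(4,4,5,5-tetramethyl-1,3,2-dioxaborolan-2-yl)deca-4,9-dienal
Conditions: Dess–Martin periodinane (1.3 equiv), CH2Cl2, 0 °C, 45 min; cold filtration through Florisil, used at once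
Reagents that add atoms: none
Why: Dess–Martin oxidation is neutral enough to avoid epimerisation at C7 and tolerates the boronate, and the hindered aldehyde does not react with the α-branched allylboronate intermolecularly during a short, cold, dilute handling.

Step 15
Reactants: 24 the aldehyde allylboronate
Product: 26 (1R,2S,3S,4Z,8Z)-3-[(tert-butyldimethylsilyl)oxy]-5,9-dimethyl-2-(propan-2-yl)cyclodeca-4,8-dien-1-ol, via macrocyclic pinacol borate 25 (not isolated)
Conditions: toluene (1 mM; 24 added over 10 h), 4 Å molecular sieves, 60 °C, 36 h; then pH 7 buffer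
Reagents that add atoms: none
Why: Proposed new method: an uncatalysed macrocyclising allylboration in which the C1 boron of the enantioenriched α-substituted allyl pinacolboronate binds the C8 aldehyde oxygen and the terminal CH2 (C9) adds through a closed six-membered Zimmerman–Traxler chair, so that the C8–C9 bond and the ten-membered ring form together while the double bond shifts to C1=C10; the six-atom tether (C2–C7) can bridge the chair only when C2 is pseudo-axial on C1 and C7 is equatorial on C8, an arrangement already preferred for 2-methyl-substituted α-branched pinacolboronates because it avoids A(1,2) strain with the C10 methyl and gauche contacts with the pinacol methyls, and this single geometry gives the Z C1=C10 alkene and relays the R configuration of C1 to the R configuration of C8 (1,3-chirality transfer, all-syn with C6 and C7) whatever the modest facial bias of the aldehyde; the closest known reaction type is the intermolecular addition of α-chiral allyl pinacolboronates to aldehydes (Z-selective, with chirality transfer) together with intramolecular allylborations that close five- to seven-membered rings, neither of which has been used to close a medium ring or to set a ring Z-trisubstituted alkene.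

Step 16
Reactants: 27 4-hydroxybenzoic acid
Product: 29 4-[(tert-butyldimethylsilyl)oxy]benzoic acid, via bis-silyl compound 28 (not isolated)
Conditions: TBSCl (2.3 equiv), imidazole (4 equiv), DMF, rt; then AcOH/THF/H2O (3:1:1), rt
Reagents that add atoms: tert-butyldimethylsilyl chloride (TBSCl), CC(C)(C)[Si](C)(C)Cl
Why: Exhaustive silylation followed by selective hydrolysis of the far more labile silyl ester leaves the phenol protected and the acid free for coupling.

Step 17
Reactants: 26 the macrocyclic alcohol; 29 4-[(tert-butyldimethylsilyl)oxy]benzoic acid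
Product: 30 (1R,2S,3S,4Z,8Z)-3-[(tert-butyldimethylsilyl)oxy]-5,9-dimethyl-2-(propan-2-yl)cyclodeca-4,8-dien-1-yl 4-[(tert-butyldimethylsilyl)oxy]benzoate
Conditions: DCC (1.5 equiv), DMAP (4-(dimethylamino)pyridine, 0.3 equiv), CH2Cl2, rt
Reagents that add atoms: none
Why: Steglich esterification acylates the only free hydroxyl (O8) through the acylpyridinium intermediate with retention at C8, since the C8–O bond is not broken.

Step 18
Reactants: 30 the bis-silyl ester
Product: 31 (1R,2R,3S,4Z,8Z)-3-hydroxy-5,9-dimethyl-2-(propan-2-yl)cyclodeca-4,8-dien-1-yl 4-hydroxybenzoate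
Conditions: HF·pyridine, pyridine, THF, 0 °C → rt
Reagents that add atoms: none
Why: Buffered fluoride cleaves the aryl and the secondary allylic silyl ethers in one operation under mildly acidic conditions that suppress 1,3-acyl migration from O8 to O6 and do not ionise the allylic alcohol.

**Compound list**
1 | neryl acetate, (2Z)-3,7-dimethylocta-2,6-dien-1-yl acetate | CC(C)=CCC/C(C)=C\COC(C)=O | starting material
2 | (2Z)-5-(3,3-dimethyloxiran-2-yl)-3-methylpent-2-en-1-yl acetate (racemic) | CC(=O)OC/C=C(C)\CCC1OC1(C)C | intermediate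
3 | (2Z)-6,7-dihydroxy-3,7-dimethyloct-2-en-1-yl acetate (racemic) | CC(=O)OC/C=C(C)\CCC(O)C(C)(C)O | intermediate
4 | (2Z)-3-methyl-6-oxohex-2-en-1-yl acetate | CC(=O)OC/C=C(C)\CCC=O | intermediate
5 | (2Z)-6-hydroxy-3-methylhex-2-en-1-yl acetate | CC(=O)OC/C=C(C)\CCCO | intermediate
6 | (2Z)-6-{[di(propan-2-yl)carbamoyl]oxy}-3-methylhex-2-en-1-yl acetate | CC(=O)OC/C=C(C)\CCCOC(=O)N(C(C)C)C(C)C | intermediate
7 | (4Z)-6-hydroxy-4-methylhex-4-en-1-yl N,N-di(propan-2-yl)carbamate | OC/C=C(C)\CCCOC(=O)N(C(C)C)C(C)C | intermediate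
8 | (4Z)-4-methyl-6-oxohex-4-en-1-yl N,N-di(propan-2-yl)carbamate | O=C/C=C(C)\CCCOC(=O)N(C(C)C)C(C)C | intermediate
9 | (4R)-4-benzyl-1,3-oxazolidin-2-one | O=C1N[C@H](Cc2ccccc2)CO1 | starting material
10 | 3-methylbutanoyl chloride | CC(C)CC(Cl)=O | starting material
11 | N-lithio-(4R)-4-benzyl-1,3-oxazolidin-2-one | [Li]N1[C@H](Cc2ccccc2)COC1=O | intermediate
12 | (4R)-4-benzyl-3-(3-methylbutanoyl)-1,3-oxazolidin-2-one | CC(C)CC(=O)N1[C@H](Cc2ccccc2)COC1=O | intermediate
13 | dibutylboron Z-enolate of 12 | CC(C)/C=C(\OB(CCCC)CCCC)N1[C@H](Cc2ccccc2)COC1=O | intermediate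
14 | O-dibutylboryl aldolate of 15 | CC(C)N(C(C)C)C(=O)OCCC/C(C)=C\[C@H](OB(CCCC)CCCC)[C@@H](C(C)C)C(=O)N1[C@H](Cc2ccccc2)COC1=O | intermediate
15 | (4R)-4-benzyl-3-[(2R,3S,4Z)-8-{[di(propan-2-yl)carbamoyl]oxy}-3-hydroxy-5-methyl-2-(propan-2-yl)oct-4-enoyl]-1,3-oxazolidin-2-one | CC(C)N(C(C)C)C(=O)OCCC/C(C)=C\[C@H](O)[C@@H](C(C)C)C(=O)N1[C@H](Cc2ccccc2)COC1=O | intermediate
16 | (4R)-4-benzyl-3-[(2R,3S,4Z)-3-[(tert-butyldimethylsilyl)oxy]-8-{[di(propan-2-yl)carbamoyl]oxy}-5-methyl-2-(propan-2-yl)oct-4-enoyl]-1,3-oxazolidin-2-one | CC(C)N(C(C)C)C(=O)OCCC/C(C)=C\[C@H](O[Si](C)(C)C(C)(C)C)[C@@H](C(C)C)C(=O)N1[C@H](Cc2ccccc2)COC1=O | intermediate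
17 | (4Z,6S,7S)-6-[(tert-butyldimethylsilyl)oxy]-8-hydroxy-4-methyl-7-(propan-2-yl)oct-4-en-1-yl N,N-di(propan-2-yl)carbamate | CC(C)N(C(C)C)C(=O)OCCC/C(C)=C\[C@H](O[Si](C)(C)C(C)(C)C)[C@@H](C(C)C)CO | intermediate
18 | (4Z,6S,7S)-6-[(tert-butyldimethylsilyl)oxy]-4-methyl-7-(propan-2-yl)-8-[(triethylsilyl)oxy]oct-4-en-1-yl N,N-di(propan-2-yl)carbamate | CC(C)N(C(C)C)C(=O)OCCC/C(C)=C\[C@H](O[Si](C)(C)C(C)(C)C)[C@@H](C(C)C)CO[Si](CC)(CC)CC | intermediate
19 | 4,4,5,5-tetramethyl-2-(prop-1-en-2-yl)-1,3,2-dioxaborolane | CC(=C)B1OC(C)(C)C(C)(C)O1 | starting material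
20 | (1S)-1-lithio derivative of 18 | [Li][C@H](OC(=O)N(C(C)C)C(C)C)CC/C(C)=C\[C@H](O[Si](C)(C)C(C)(C)C)[C@@H](C(C)C)CO[Si](CC)(CC)CC | intermediate
21 | lithium (pinacolato)(prop-1-en-2-yl)borate complex of 20, S at C1 | [Li+].CC(=C)[B-]1(OC(C)(C)C(C)(C)O1)[C@H](OC(=O)N(C(C)C)C(C)C)CC/C(C)=C\[C@H](O[Si](C)(C)C(C)(C)C)[C@@H](C(C)C)CO[Si](CC)(CC)CC | intermediate
22 | 2-[(3R,6Z,8S,9S)-8-[(tert-butyldimethylsilyl)oxy]-2,6-dimethyl-9-(propan-2-yl)-10-[(triethylsilyl)oxy]deca-1,6-dien-3-yl]-4,4,5,5-tetramethyl-1,3,2-dioxaborolane | C=C(C)[C@H](B1OC(C)(C)C(C)(C)O1)CC/C(C)=C\[C@H](O[Si](C)(C)C(C)(C)C)[C@@H](C(C)C)CO[Si](CC)(CC)CC | intermediate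
23 | (2S,3S,4Z,8R)-3-[(tert-butyldimethylsilyl)oxy]-5,9-dimethyl-2-(propan-2-yl)-8-(4,4,5,5-tetramethyl-1,3,2-dioxaborolan-2-yl)deca-4,9-dien-1-ol | C=C(C)[C@H](B1OC(C)(C)C(C)(C)O1)CC/C(C)=C\[C@H](O[Si](C)(C)C(C)(C)C)[C@@H](C(C)C)CO | intermediate
24 | (2R,3S,4Z,8R)-3-[(tert-butyldimethylsilyl)oxy]-5,9-dimethyl-2-(propan-2-yl)-8-(4,4,5,5-tetramethyl-1,3,2-dioxaborolan-2-yl)deca-4,9-dienal | C=C(C)[C@H](B1OC(C)(C)C(C)(C)O1)CC/C(C)=C\[C@H](O[Si](C)(C)C(C)(C)C)[C@@H](C(C)C)C=O | intermediate
25 | 2-{[(1R,2S,3S,4Z,8Z)-3-[(tert-butyldimethylsilyl)oxy]-5,9-dimethyl-2-(propan-2-yl)cyclodeca-4,8-dien-1-yl]oxy}-4,4,5,5-tetramethyl-1,3,2-dioxaborolane | C/C1=C/[C@H](O[Si](C)(C)C(C)(C)C)[C@@H](C(C)C)[C@H](OB2OC(C)(C)C(C)(C)O2)C/C(C)=C\CC1 | intermediate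
26 | (1R,2S,3S,4Z,8Z)-3-[(tert-butyldimethylsilyl)oxy]-5,9-dimethyl-2-(propan-2-yl)cyclodeca-4,8-dien-1-ol | C/C1=C/[C@H](O[Si](C)(C)C(C)(C)C)[C@@H](C(C)C)[C@H](O)C/C(C)=C\CC1 | intermediate
27 | 4-hydroxybenzoic acid | OC(=O)c1ccc(O)cc1 | starting material
28 | tert-butyldimethylsilyl 4-[(tert-butyldimethylsilyl)oxy]benzoate | CC(C)(C)[Si](C)(C)OC(=O)c1ccc(O[Si](C)(C)C(C)(C)C)cc1 | intermediate
29 | 4-[(tert-butyldimethylsilyl)oxy]benzoic acid | CC(C)(C)[Si](C)(C)Oc1ccc(cc1)C(O)=O | intermediate
30 | (1R,2S,3S,4Z,8Z)-3-[(tert-butyldimethylsilyl)oxy]-5,9-dimethyl-2-(propan-2-yl)cyclodeca-4,8-dien-1-yl 4-[(tert-butyldimethylsilyl)oxy]benzoate | C/C1=C/[C@H](O[Si](C)(C)C(C)(C)C)[C@@H](C(C)C)[C@H](OC(=O)c2ccc(O[Si](C)(C)C(C)(C)C)cc2)C/C(C)=C\CC1 | intermediate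
31 | (1R,2R,3S,4Z,8Z)-3-hydroxy-5,9-dimethyl-2-(propan-2-yl)cyclodeca-4,8-dien-1-yl 4-hydroxybenzoate | C/C1=C/[C@H](O)[C@@H](C(C)C)[C@H](OC(=O)c2ccc(O)cc2)C/C(C)=C\CC1 | target

**Step count and risks**
Total step count: 18. Longest linear sequence: 16 steps (steps 1–6, 8–15, 17 and 18, from neryl acetate).

Three steps most likely to fail:

Step 15 (the proposed new macrocyclising allylboration). The risks are oligomerisation at the low effective molarity of ten-membered rings, a competing boat or diequatorial transition state that would give the E-alkene or the C8 epimer, and a 1,3-boryl shift on prolonged heating. The fallback uses known chemistry only, sets out from 17 and comes back at 26. Compound 17 is oxidised with Dess–Martin periodinane to the aldehyde F1. Reagent-controlled Brown allylboration with B-methallyldiisopinocampheylborane, made from (+)-Ipc2BOMe (derived from (−)-α-pinene) and methallylmagnesium chloride (Et2O, −78 °C; then NaOH, H2O2), gives the 8R homoallylic alcohol F2. The carbamate is cleaved with LiAlH4 (THF, 0 → 50 °C) to the diol F3. PhI(OAc)2 with catalytic TEMPO oxidises only the primary hydroxyl to the hydroxy aldehyde F4. Wittig methylenation with Ph3P=CH2 gives the triene F5. Ring-closing metathesis with the second-generation Grubbs catalyst RuCl2(SIMes)(PCy3)(=CHPh) in toluene at 1 mM and 80 °C then joins the vinyl and methallyl termini; the Z-trisubstituted alkene is expected to be favoured in a ten-membered ring that already holds one Z-alkene, giving 26.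

Step 12 (lithiation–borylation on a polyfunctional substrate). The risks are incomplete or unselective deprotonation, a sluggish 1,2-shift in the presence of sparteine and excess base, and erosion of the enantiomer ratio. The fallback sets out from 18 and comes back at 22; it separates the asymmetric deprotonation from the borylation by passing through an isolable, configurationally stable tin compound. The lithiated carbamate from s-BuLi and (−)-sparteine is trapped with Me3SnCl (retention) to give the stannane F6, which is purified and checked for enantiomer ratio. Tin–lithium exchange with n-BuLi (Et2O, −78 °C, retention) then regenerates the S-lithio carbamate free of diamine and excess s-BuLi; 19 is added and the mixture is warmed to give 22.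

Step 10 (reductive removal of the auxiliary from the hindered α-isopropyl β-silyloxy imide). The risks are slow reduction, endocyclic opening of the oxazolidinone, and silyl migration from O6 to O8. The fallback sets out from 15 and comes back at 18, reducing before silylation and then telling the two hydroxyls apart by sterics. NaBH4 in THF/H2O (0 °C → rt) reduces the β-hydroxy imide 15 directly to the diol F7. Et3SiCl and imidazole at −40 °C silylate only the primary hydroxyl to give the mono-triethylsilyl ether F8. TBSOTf with 2,6-lutidine then gives 18, so compounds 16 and 17 are bypassed.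

**Further compounds**
F1 | step 15 | (4Z,6S,7R)-6-[(tert-butyldimethylsilyl)oxy]-4-methyl-8-oxo-7-(propan-2-yl)oct-4-en-1-yl N,N-di(propan-2-yl)carbamate | CC(C)N(C(C)C)C(=O)OCCC/C(C)=C\[C@H](O[Si](C)(C)C(C)(C)C)[C@@H](C(C)C)C=O
F2 | step 15 | (4Z,6S,7S,8R)-6-[(tert-butyldimethylsilyl)oxy]-8-hydroxy-4,10-dimethyl-7-(propan-2-yl)undeca-4,10-dien-1-yl N,N-di(propan-2-yl)carbamate | CC(C)N(C(C)C)C(=O)OCCC/C(C)=C\[C@H](O[Si](C)(C)C(C)(C)C)[C@@H](C(C)C)[C@H](O)CC(C)=C
F3 | step 15 | (4Z,6S,7S,8R)-6-[(tert-butyldimethylsilyl)oxy]-4,10-dimethyl-7-(propan-2-yl)undeca-4,10-diene-1,8-diol | OCCC/C(C)=C\[C@H](O[Si](C)(C)C(C)(C)C)[C@@H](C(C)C)[C@H](O)CC(C)=C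
F4 | step 15 | (4Z,6S,7S,8R)-6-[(tert-butyldimethylsilyl)oxy]-8-hydroxy-4,10-dimethyl-7-(propan-2-yl)undeca-4,10-dienal | O=CCC/C(C)=C\[C@H](O[Si](C)(C)C(C)(C)C)[C@@H](C(C)C)[C@H](O)CC(C)=C
F5 | step 15 | (4R,5S,6S,7Z)-6-[(tert-butyldimethylsilyl)oxy]-2,8-dimethyl-5-(propan-2-yl)dodeca-1,7,11-trien-4-ol | C=CCC/C(C)=C\[C@H](O[Si](C)(C)C(C)(C)C)[C@@H](C(C)C)[C@H](O)CC(C)=C
F6 | step 12 | (1S,4Z,6S,7S)-6-[(tert-butyldimethylsilyl)oxy]-4-methyl-7-(propan-2-yl)-8-[(triethylsilyl)oxy]-1-(trimethylstannyl)oct-4-en-1-yl N,N-di(propan-2-yl)carbamate | C[Sn](C)(C)[C@H](OC(=O)N(C(C)C)C(C)C)CC/C(C)=C\[C@H](O[Si](C)(C)C(C)(C)C)[C@@H](C(C)C)CO[Si](CC)(CC)CC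
F7 | step 10 | (4Z,6S,7S)-6,8-dihydroxy-4-methyl-7-(propan-2-yl)oct-4-en-1-yl N,N-di(propan-2-yl)carbamate | CC(C)N(C(C)C)C(=O)OCCC/C(C)=C\[C@H](O)[C@@H](C(C)C)CO
F8 | step 10 | (4Z,6S,7S)-6-hydroxy-4-methyl-7-(propan-2-yl)-8-[(triethylsilyl)oxy]oct-4-en-1-yl N,N-di(propan-2-yl)carbamate | CC(C)N(C(C)C)C(=O)OCCC/C(C)=C\[C@H](O)[C@@H](C(C)C)CO[Si](CC)(CC)CC
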